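If the north flask's substrate goes on falling by one factor per unit of time, a single constant carries it from the readings to the asked time.

the same everywhere: substrate 0.016 M; gas 7.8 mM (held); initiator 0.16 mM

|  | remark | time |
|---|---|---|
| north | the very flask that is asked about, followed so far |  |
| flask |  | 20 min |

north run (percent of the substrate charged)

| time / min | substrate / % | product / % |
|---|---|---|
| 1.00 | 45 | 48 |
| 2.00 | 19 | 84 |
| 3.00 | 5 | 92 |
| 4.00 | 4 | 97 |

(readings scatter by 2 percentage points)

- at the start none of the gas is in solution
- the reaction counts as stopped when no species that holds the substrate changes by six tenths of a point or more over the second half of the time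

* why nothing more happens at 20 min, or that something still does (it is still moving / all of the substrate has reacted / forward and back rates have come level)
* share of the substrate used up at 20 min
* product at 20 min, in percent of the substrate charged

The reckoning integrates one rate law, with k as the pseudo-first-order constant, the fractional loss of substrate per unit of time:

−dc_substrate/dt = k c_substrate, so c_substrate / c_start = exp(−k t)

k = ln(1 / 19%) / 2.00 min = 0.830 min⁻¹

This k is a reading, and it carries the scatter of 2 percentage points.

Two extreme flasks bracket the answer. In the first, the law holds to the end:

k t = 16.6 at 20 min

The substrate left is then exp(−k t), far below the last reading. In the second, the reaction dies just after 4.00 min, so the substrate stays at 4% and conversion stops at 96.0%.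

The real flask lies between these, and my reckoning puts it near the first. The law gives 3.62% at 4.00 min against a reading of 4%, a gap inside the scatter, so the readings show no stop. Substrate and product there sum to 101%, so the product should take up what the substrate loses.

The forecast says all of the substrate has reacted, with conversion 100% (95% to 100%) and product 99% (94% to 100%), on the ground: “The simplest reading is an essentially irreversible reaction”.

    coupling partner + first chain carrier → product + second chain carrier (k = 5.20 × 10⁶ L mol⁻¹ s⁻¹)
    substrate + initiating radical → capped initiator + first chain carrier (k = 1.50 × 10⁸ L mol⁻¹ s⁻¹)
    initiator → 2 initiating radical (k = 2.70 × 10⁻⁵ s⁻¹)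
    substrate + second chain carrier → by-product + first chain carrier (k = 1.90 × 10⁶ L mol⁻¹ s⁻¹)
    gas ⇌ coupling partner, rate k5*(csat - [coupling partner]) (kL = 0.980 s⁻¹)
    2 second chain carrier → ended chains A (k = 5.70 × 10⁷ L mol⁻¹ s⁻¹)
    2 first chain carrier → ended chains B (k = 1.20 × 10⁸ L mol⁻¹ s⁻¹)

At 20 min the flask stands at 100% conversion and >99.9% product: all of the substrate has reacted. Of the substrate 0% is left, less than the 97% of its own charge that remains of the initiator. With k, 90.0% of the conversion comes at 2.77 min, and the flask reaches that share at 2.61 min. The neighbour flask, left until 50 min, stands at k t = 41.5, and it holds 0% of its substrate and 92% of its initiator.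

The earlier runs and the new flask come from a simulation with constants of no real substance.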